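The diaryl ether between ring A (the methoxy arene) and ring B (the para-phenylene) is the bond on which the route rests. Its oxygen sits on ring A C3, ortho to the C4 oxygen and meta to the bridge carbon C1, while ring B carries oxygen para to its bridge: the ortho-oxygenated, para-alkylated pattern that phenol oxidation delivers. In one operation, Tl(NO3)3 oxidation followed by zinc reduction joins the ring B phenol oxygen to ring A and closes the 19-membered ring. The precursor is an open chain with ring A as a 2,6-dibromophenol, ring B as a 2,6-dichlorophenol and the ring C oxygen benzylated, built from a C–O–D diaryl ether by Wittig and Horner–Wadsworth–Emmons olefinations.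

Key step: step 10

Remark: ring C is the phenol ring and ring D the unsubstituted meta-phenylene. Commercial supply of compound 2 is assumed. The alkenes of 9 and 13 are carried as geometric mixtures because step 8 saturates both. Thallium salts are acutely toxic, so step 10 calls for small scale and containment.

Step 1
Reactants: 1 4-benzyloxy-3-hydroxybenzaldehyde; 2 diethyl (3-bromobenzyl)phosphonate
Product: 3 diethyl {[3-(2-benzyloxy-5-formylphenoxy)phenyl]methyl}phosphonate
Conditions: CuI (10 mol%), N,N-dimethylglycine·HCl (30 mol%), Cs2CO3 (2 equiv), dioxane, 90 °C, Ar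
Reagents that add atoms: none
Why: Ligand-accelerated Ullmann diaryl ether synthesis; the phenol of 1 is meta to the formyl group and therefore a good nucleophile, the bromide of 2 is unhindered, and carbonate in dioxane is far too weak to deprotonate the benzylic phosphonate, so no olefination of the aldehyde should compete.

Step 2
Reactants: 3 diethyl {[3-(2-benzyloxy-5-formylphenoxy)phenyl]methyl}phosphonate
Product: 4 diethyl ({3-[2-benzyloxy-5-(hydroxymethyl)phenoxy]phenyl}methyl)phosphonate
Conditions: NaBH4, MeOH/THF, 0 °C
Reagents that add atoms: none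
Why: Borohydride reduction of an aryl aldehyde; the phosphonate ester and both ether types are inert to NaBH4.

Step 3
Reactants: 4 diethyl ({3-[2-benzyloxy-5-(hydroxymethyl)phenoxy]phenyl}methyl)phosphonate
Product: 5 {4-benzyloxy-3-[3-(diethoxyphosphorylmethyl)phenoxy]benzyl}triphenylphosphonium bromide
Conditions: PPh3·HBr (1.1 equiv), MeCN, reflux
Reagents that add atoms: triphenylphosphine hydrobromide, Br.P(c1ccccc1)(c1ccccc1)c1ccccc1
Why: Direct phosphonium salt formation from a benzylic alcohol; the para-benzyloxy group makes acid-promoted ionisation of the alcohol easy and PPh3 captures the benzylic electrophile, while the weakly acidic reagent should spare the aryl benzyl ether and the phosphonate ester.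

Step 4
Reactants: 6 3,5-dichloro-4-hydroxybenzaldehyde
Product: 7 3,5-dichloro-4-(methoxymethoxy)benzaldehyde
Conditions: MOMCl, iPr2NEt, CH2Cl2, 0 °C to rt
Reagents that add atoms: chloromethyl methyl ether, COCCl
Why: Williamson-type O-alkylation of the acidic phenol; masking it keeps the aldehyde from being deactivated as a vinylogous carboxylate and keeps the phenol from quenching the ylide in step 5.

Step 5
Reactants: 5 {4-benzyloxy-3-[3-(diethoxyphosphorylmethyl)phenoxy]benzyl}triphenylphosphonium bromide; 7 3,5-dichloro-4-(methoxymethoxy)benzaldehyde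
Product: 9 diethyl {[3-(2-benzyloxy-5-{2-[3,5-dichloro-4-(methoxymethoxy)phenyl]ethenyl}phenoxy)phenyl]methyl}phosphonate (E/Z mixture), via phosphonium ylide 8 (not isolated)
Conditions: K2CO3 (3 equiv), 18-crown-6 (cat.), CH2Cl2, reflux
Reagents that add atoms: none
Why: Wittig olefination under solid–liquid phase transfer; carbonate can deprotonate the phosphonium methylene but not the benzylic phosphonate, which is about ten pKa units less acidic, so only the ring C arm should react with the electron-poor aldehyde.

Step 6
Reactants: 10 3,5-dibromo-4-hydroxybenzaldehyde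
Product: 11 3,5-dibromo-4-(methoxymethoxy)benzaldehyde
Conditions: MOMCl, iPr2NEt, CH2Cl2, 0 °C to rt
Reagents that add atoms: chloromethyl methyl ether, COCCl
Why: Williamson-type O-alkylation, for the same reason as in step 4.

Step 7
Reactants: 9 diethyl {[3-(2-benzyloxy-5-{2-[3,5-dichloro-4-(methoxymethoxy)phenyl]ethenyl}phenoxy)phenyl]methyl}phosphonate; 11 3,5-dibromo-4-(methoxymethoxy)benzaldehyde
Product: 13 1-benzyloxy-2-(3-{(E)-2-[3,5-dibromo-4-(methoxymethoxy)phenyl]ethenyl}phenoxy)-4-{2-[3,5-dichloro-4-(methoxymethoxy)phenyl]ethenyl}benzene, via potassium phosphonate carbanion 12 (not isolated)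
Conditions: KOtBu (1.2 equiv), THF, 0 °C; then 11, 0 °C to rt
Reagents that add atoms: none
Why: Horner–Wadsworth–Emmons olefination; the stronger base now deprotonates the benzylic phosphonate, the only acidic site left, and the carbanion should add to the non-enolisable aldehyde and lose diethyl phosphate to give mainly the E alkene, with aryl halides and both ether types inert to alkoxide at this temperature.

Step 8
Reactants: 13 1-benzyloxy-2-(3-{(E)-2-[3,5-dibromo-4-(methoxymethoxy)phenyl]ethenyl}phenoxy)-4-{2-[3,5-dichloro-4-(methoxymethoxy)phenyl]ethenyl}benzene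
Product: 14 1-benzyloxy-2-(3-{2-[3,5-dibromo-4-(methoxymethoxy)phenyl]ethyl}phenoxy)-4-{2-[3,5-dichloro-4-(methoxymethoxy)phenyl]ethyl}benzene
Conditions: TsNHNH2 (large excess, in portions), NaOAc, DME/H2O, reflux
Reagents that add atoms: none
Why: Diimide reduction; diimide generated in the flask transfers two hydrogens concertedly to each stilbene C=C and should leave C–Br, C–Cl and the benzyl ether untouched, which catalytic hydrogenation would not, and any stray loss of a MOM group is harmless because step 9 removes both.

Step 9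
Reactants: 14 1-benzyloxy-2-(3-{2-[3,5-dibromo-4-(methoxymethoxy)phenyl]ethyl}phenoxy)-4-{2-[3,5-dichloro-4-(methoxymethoxy)phenyl]ethyl}benzene
Product: 15 2,6-dibromo-4-[2-(3-{2-benzyloxy-5-[2-(3,5-dichloro-4-hydroxyphenyl)ethyl]phenoxy}phenyl)ethyl]phenol
Conditions: conc. HCl (cat.), MeOH/THF, 50 °C
Reagents that add atoms: none
Why: Acid-catalysed acetal cleavage (transacetalisation of the MOM ethers to methanol) should free both halophenols, while the aryl benzyl ether, the diaryl ether and the aryl halides are stable to dilute HCl.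

Step 10
Reactants: 15 2,6-dibromo-4-[2-(3-{2-benzyloxy-5-[2-(3,5-dichloro-4-hydroxyphenyl)ethyl]phenoxy}phenyl)ethyl]phenol
Product: 17 bromo-dichloro macrocyclic phenol (ring A: 2-aryloxy-6-bromophenol; ring B: 2,6-dichlorophenoxy; ring C: benzyl ether), via macrocyclic 6-aryloxy-6-bromocyclohexa-2,4-dienone 16 (not isolated)
Conditions: Tl(NO3)3·3H2O (2.5 equiv), MeOH/THF, ca. 1 mM, −20 to 0 °C; then Zn dust, AcOH, rt
Reagents that add atoms: none
Why: Tl(NO3)3 should bind the more easily oxidised 2,6-dibromophenol of ring A and remove two electrons from it (trivalent thallium leaving as monovalent thallium), giving a phenoxonium-type species whose para position is blocked by the bridge; the ring B phenol oxygen then adds intramolecularly to a bromine-bearing ortho carbon to give dienone 16, and zinc in acetic acid reductively expels that bromide and rearomatises ring A to phenol 17. The closest known reaction type is the thallium trinitrate oxidative coupling of pairs of ortho,ortho'-dihalophenols to isodityrosine-type diaryl ethers. The 19-membered ring closes end to end through this single intramolecular oxygen-to-ring-carbon attack, a macrocyclisation outside the range of Baldwin constraints that is run at high dilution to suppress dimers. No stereocentre is created in the product, since the sp3 carbon of 16 is racemic and is erased on reduction. The step needs chemoselection between the two phenols and C–O over C–C bond formation: bromine against chlorine substitution sets the order of oxidation potentials, and halogens at all four ortho positions together with alkyl groups at both para positions leave oxygen attack at an ortho carbon as the only productive path. The benzyl ether keeps the ring C oxygen out of the oxidation and leaves the ring A hydroxyl as the only free phenol for step 11.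

Step 11
Reactants: 17 bromo-dichloro macrocyclic phenol
Product: 18 ring A methyl ether of 17 (bromo-dichloro macrocycle with ring A methoxy and ring C benzyloxy)
Conditions: MeI, K2CO3, DMF, rt to 40 °C
Reagents that add atoms: iodomethane, CI
Why: Williamson O-methylation; the ring A hydroxyl, acidified by its ortho bromine and aryloxy neighbours, is the only free OH, so the methyl group can go nowhere else.

Step 12
Reactants: 18 ring A methyl ether of 17
Product: 19 target macrocycle CNP0132125.0 (ring A methoxy; ring C hydroxy; no halogen)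
Conditions: H2 (1–3 atm), 10% Pd/C, NaOAc, MeOH/THF, rt
Reagents that add atoms: none
Why: Heterogeneous palladium hydrogenolysis; acetate-buffered hydrodehalogenation should remove the bromine and both chlorines, and the same catalyst cleaves the benzyl ether, while the aryl methyl ether and the diaryl ethers are not hydrogenolysed.

Compound list
1 | 4-benzyloxy-3-hydroxybenzaldehyde | O=Cc1ccc(OCc2ccccc2)c(O)c1 | starting material
2 | diethyl (3-bromobenzyl)phosphonate | CCOP(=O)(Cc1cccc(Br)c1)OCC | starting material
3 | diethyl {[3-(2-benzyloxy-5-formylphenoxy)phenyl]methyl}phosphonate | CCOP(=O)(Cc1cccc(Oc2cc(C=O)ccc2OCc2ccccc2)c1)OCC | intermediate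
4 | diethyl ({3-[2-benzyloxy-5-(hydroxymethyl)phenoxy]phenyl}methyl)phosphonate | CCOP(=O)(Cc1cccc(Oc2cc(CO)ccc2OCc2ccccc2)c1)OCC | intermediate
5 | {4-benzyloxy-3-[3-(diethoxyphosphorylmethyl)phenoxy]benzyl}triphenylphosphonium bromide | CCOP(=O)(Cc1cccc(Oc2cc(C[P+](c3ccccc3)(c3ccccc3)c3ccccc3)ccc2OCc2ccccc2)c1)OCC.[Br-] | intermediate
6 | 3,5-dichloro-4-hydroxybenzaldehyde | O=Cc1cc(Cl)c(O)c(Cl)c1 | starting material
7 | 3,5-dichloro-4-(methoxymethoxy)benzaldehyde | COCOc1c(Cl)cc(C=O)cc1Cl | intermediate
8 | phosphonium ylide of 5 ({4-benzyloxy-3-[3-(diethoxyphosphorylmethyl)phenoxy]benzylidene}triphenylphosphorane) | CCOP(=O)(Cc1cccc(Oc2cc(C=P(c3ccccc3)(c3ccccc3)c3ccccc3)ccc2OCc2ccccc2)c1)OCC | intermediate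
9 | diethyl {[3-(2-benzyloxy-5-{2-[3,5-dichloro-4-(methoxymethoxy)phenyl]ethenyl}phenoxy)phenyl]methyl}phosphonate, E/Z mixture | CCOP(=O)(Cc1cccc(Oc2cc(C=Cc3cc(Cl)c(OCOC)c(Cl)c3)ccc2OCc2ccccc2)c1)OCC | intermediate
10 | 3,5-dibromo-4-hydroxybenzaldehyde | O=Cc1cc(Br)c(O)c(Br)c1 | starting material
11 | 3,5-dibromo-4-(methoxymethoxy)benzaldehyde | COCOc1c(Br)cc(C=O)cc1Br | intermediate
12 | potassium phosphonate carbanion of 9 | CCOP(=O)([CH-]c1cccc(Oc2cc(C=Cc3cc(Cl)c(OCOC)c(Cl)c3)ccc2OCc2ccccc2)c1)OCC.[K+] | intermediate
13 | 1-benzyloxy-2-(3-{(E)-2-[3,5-dibromo-4-(methoxymethoxy)phenyl]ethenyl}phenoxy)-4-{2-[3,5-dichloro-4-(methoxymethoxy)phenyl]ethenyl}benzene, second alkene as E/Z mixture | COCOc1c(Br)cc(/C=C/c2cccc(Oc3cc(C=Cc4cc(Cl)c(OCOC)c(Cl)c4)ccc3OCc3ccccc3)c2)cc1Br | intermediate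
14 | 1-benzyloxy-2-(3-{2-[3,5-dibromo-4-(methoxymethoxy)phenyl]ethyl}phenoxy)-4-{2-[3,5-dichloro-4-(methoxymethoxy)phenyl]ethyl}benzene | COCOc1c(Br)cc(CCc2cccc(Oc3cc(CCc4cc(Cl)c(OCOC)c(Cl)c4)ccc3OCc3ccccc3)c2)cc1Br | intermediate
15 | 2,6-dibromo-4-[2-(3-{2-benzyloxy-5-[2-(3,5-dichloro-4-hydroxyphenyl)ethyl]phenoxy}phenyl)ethyl]phenol | Oc1c(Br)cc(CCc2cccc(Oc3cc(CCc4cc(Cl)c(O)c(Cl)c4)ccc3OCc3ccccc3)c2)cc1Br | intermediate
16 | macrocyclic 6-aryloxy-2,6-dibromocyclohexa-2,4-dienone (ring A oxidised, racemic at the sp3 carbon) | O=C1C(Br)=CC2=CC1(Br)Oc1c(Cl)cc(cc1Cl)CCc1ccc(OCc3ccccc3)c(c1)Oc1cccc(c1)CC2 | intermediate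
17 | bromo-dichloro macrocyclic phenol (ring A 2-aryloxy-6-bromophenol, ring B 2,6-dichlorophenoxy, ring C benzyl ether) | Oc1c(Br)cc2cc1Oc1c(Cl)cc(cc1Cl)CCc1ccc(OCc3ccccc3)c(c1)Oc1cccc(c1)CC2 | intermediate
18 | ring A methyl ether of 17 | COc1c(Br)cc2cc1Oc1c(Cl)cc(cc1Cl)CCc1ccc(OCc3ccccc3)c(c1)Oc1cccc(c1)CC2 | intermediate
19 | CNP0132125.0, 19-membered bis(bibenzyl) bis(diaryl ether) with ring A methoxy and ring C hydroxy, no stereocentre | COc1ccc2cc1Oc1ccc(cc1)CCc1ccc(O)c(c1)Oc1cccc(c1)CC2 | target

Total step count: 12.
Longest linear sequence: 10 steps (steps 1, 2, 3, 5, 7, 8, 9, 10, 11, 12); steps 4 and 6 are one-step side branches.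

Steps most likely to fail

Step 10. Intermolecular phenol coupling may outrun ring closure and give dimers and oligomers, the phenolic product may be oxidised further, or the oxidant may attack the electron-rich ring C. The fallback forms the same ring A–O–ring B bond by intramolecular Ullmann etherification in place of phenol oxidation. It sets out from compound 5. Under the conditions of step 5, ylide 8 is condensed with commercial 4-(methoxymethoxy)benzaldehyde to give the stilbene phosphonate F1. Deprotonation with KOtBu and reaction with commercial 3-bromo-4-methoxybenzaldehyde gives the bis-stilbene F2. Diimide reduction as in step 8 gives the saturated aryl bromide F3, and HCl in MeOH frees the ring B phenol F4. CuBr·SMe2 and NaH in refluxing pyridine at high dilution then close the macrocycle to the benzyl ether of the target F5. Hydrogenolysis over Pd/C comes back to the route at compound 19.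

Step 1. Oxidative addition of the unactivated bromide may be slow, so that base-promoted condensation between the benzylic phosphonate and the aldehyde, or thermal decay of the aldehyde, takes over. The fallback makes the diaryl ether by room-temperature oxidative copper coupling with a boronic acid and installs phosphorus afterwards. It sets out from compound 1. Chan–Lam–Evans coupling with 3-(hydroxymethyl)phenylboronic acid (Cu(OAc)2, pyridine, 4 Å MS, CH2Cl2, air) gives the hydroxymethyl diaryl ether aldehyde F6. Appel bromination (CBr4, PPh3, CH2Cl2, 0 °C) gives the benzylic bromide F7. A Michaelis–Arbuzov reaction with P(OEt)3 at 120 °C comes back to the route at compound 3.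

Step 12. The hydrogenolysis may stall after loss of bromine and benzyl as liberated halide poisons the catalyst surface, leaving the two hindered ring B chlorines in place. The fallback separates the two tasks and uses homogeneous chemistry for each. It sets out from compound 18. BCl3 with pentamethylbenzene (CH2Cl2, −78 °C) removes the benzyl group and gives the halogenated macrocyclic phenol F8. Transfer hydrodehalogenation with (IPr)Pd(allyl)Cl (IPr = 1,3-bis(2,6-diisopropylphenyl)imidazol-2-ylidene), NaOtBu and iPrOH at 60 °C then removes the bromine and both chlorines and arrives at compound 19.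

Further compounds
F1 | step 10 | diethyl {[3-(2-benzyloxy-5-{2-[4-(methoxymethoxy)phenyl]ethenyl}phenoxy)phenyl]methyl}phosphonate, E/Z mixture | CCOP(=O)(Cc1cccc(Oc2cc(C=Cc3ccc(OCOC)cc3)ccc2OCc2ccccc2)c1)OCC
F2 | step 10 | 1-benzyloxy-2-{3-[(E)-2-(3-bromo-4-methoxyphenyl)ethenyl]phenoxy}-4-{2-[4-(methoxymethoxy)phenyl]ethenyl}benzene | COc1ccc(/C=C/c2cccc(Oc3cc(C=Cc4ccc(OCOC)cc4)ccc3OCc3ccccc3)c2)cc1Br
F3 | step 10 | 1-benzyloxy-2-{3-[2-(3-bromo-4-methoxyphenyl)ethyl]phenoxy}-4-{2-[4-(methoxymethoxy)phenyl]ethyl}benzene | COc1ccc(CCc2cccc(Oc3cc(CCc4ccc(OCOC)cc4)ccc3OCc3ccccc3)c2)cc1Br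
F4 | step 10 | 4-[2-(4-benzyloxy-3-{3-[2-(3-bromo-4-methoxyphenyl)ethyl]phenoxy}phenyl)ethyl]phenol | COc1ccc(CCc2cccc(Oc3cc(CCc4ccc(O)cc4)ccc3OCc3ccccc3)c2)cc1Br
F5 | step 10 | ring C benzyl ether of the target macrocycle | COc1ccc2cc1Oc1ccc(cc1)CCc1ccc(OCc3ccccc3)c(c1)Oc1cccc(c1)CC2
F6 | step 1 | 4-benzyloxy-3-[3-(hydroxymethyl)phenoxy]benzaldehyde | O=Cc1ccc(OCc2ccccc2)c(Oc2cccc(CO)c2)c1
F7 | step 1 | 4-benzyloxy-3-[3-(bromomethyl)phenoxy]benzaldehyde | O=Cc1ccc(OCc2ccccc2)c(Oc2cccc(CBr)c2)c1
F8 | step 12 | bromo-dichloro macrocycle with ring A methoxy and free ring C hydroxyl | COc1c(Br)cc2cc1Oc1c(Cl)cc(cc1Cl)CCc1ccc(O)c(c1)Oc1cccc(c1)CC2
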